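## Analysis of the target

Target 14 is the stearic ester of a primary benzylic alcohol on a 2,3-dihydro-1-benzoxepine. Ring A is the benzene ring. Ring B is the seven-membered oxepine O1–C2–C3–C4–C5–C5a–C9a, in which C2 is an OCH2 group, C3 carries an exocyclic methylene and C4=C5 is a cis alkene conjugated with ring A on one side and with the exocyclic alkene on the other. The acyloxymethyl group sits on C7, para to O1. There is no stereocentre. The only stereochemical element is the C4=C5 geometry, which the ring enforces once closed, but which must already be cis for any ring closure that does not itself form this bond. The sensitive parts are the 2-substituted 1,3-diene (acid can move the exocyclic alkene into the ring, and it can polymerise or oxidise), the allylic aryl ether at C2, and the benzylic ester, which rules out strong nucleophiles, hydride and hydrogenolysis at the end. The difficulty is to close a seven-membered ring with three contiguous sp2 carbons and to place the exocyclic alkene without isomerising it. The strategy rests on the O1–C2–C3 segment: if C2 is removed and O1 joined to C3, ring B contracts to the six-membered lactone ring of a coumarin. That lactone already holds the aryl–O1 bond, C3 at the carbonyl oxidation level and the cis C4=C5 alkene, and the C7 substituent falls on coumarin position 6.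

## Retrosynthetic reasoning

**Ester C–O bond.** The acyl–oxygen bond of 14 is cut first, giving (3-methylene-2,3-dihydro-1-benzoxepin-7-yl)methanol 12 and stearoyl chloride 13. A fatty ester would not survive the organolithium and titanium reagents needed to build ring B, so it goes on last. The forward acylation must be run with base present, because acid could draw the exocyclic alkene into the ring.

**Silyl ether O–Si bond.** Alcohol 12 is traced to its triisopropylsilyl ether 11, triisopropyl[(3-methylene-2,3-dihydro-1-benzoxepin-7-yl)methoxy]silane. The benzylic oxygen has to stay masked from the lactone stage to the diene stage. A bulky silyl group resists an alkyllithium and a Lewis-acidic methylenation, and comes off without acid or hydrogen.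

**Exocyclic C3=CH2 bond.** The methylene carbon of 11 is removed to leave the ketone 9, 7-{[(triisopropylsilyl)oxy]methyl}-1-benzoxepin-3(2H)-one, with dibromomethane 10 as the one-carbon source. The cut is made at the double bond because carbonyl olefination fixes the alkene position without ambiguity, whereas an elimination could lose a hydrogen from C2 or C4 instead. The cut also raises C3 to the carbonyl level, which opens the next disconnection. The forward step must be non-basic, since the C2 hydrogens of 9 lie between O1 and the carbonyl group and the enone is a conjugate acceptor.

**O1–C2 and C2–C3 bonds (key disconnection).** In 9 both bonds to C2 are cut. C2 then leaves as a single carbon that is nucleophilic toward C3 and electrophilic toward O1, that is, as the carbenoid chloromethyllithium 6, generated from bromochloromethane 5. Joining O1 to C3 leaves the lactone 4, 6-{[(triisopropylsilyl)oxy]methyl}-2H-chromen-2-one. Cutting only O1–C2 would lead to an open-chain cis chloromethyl enone whose alkene geometry would have to be made selectively. The double cut instead returns to a bicyclic lactone in which the aryl–O1 bond, the C3 carbonyl carbon and the cis C4=C5 alkene are already assembled. In the forward direction 6 must add once, and only at the carbonyl carbon, to give the tetrahedral alkoxide 7. Alkoxide 7 must then open to the cis enone phenoxide 8, and 8 must close the seven-membered ring by displacing chloride. Source 5 is preferred to its iodo analogue paired with a methyllithium reagent, because that pairing would leave a methyl halide able to cap the phenoxide of 8, whereas 5 leaves only a sluggish primary alkyl bromide.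

**Silyl ether of the lactone.** Lactone 4 is traced to 6-(hydroxymethyl)-2H-chromen-2-one 3 by removing the silyl group. The forward silylation of a primary alcohol is routine and leaves the lactone untouched.

**Benzylic C–O bond.** Alcohol 3 comes from 6-(bromomethyl)-2H-chromen-2-one 2 by exchanging oxygen for bromine. The forward hydrolysis must be buffered so that the lactone stays closed.

**Benzylic C–Br bond.** Bromide 2 comes from commercial 6-methyl-2H-chromen-2-one 1. The methyl group is the only sp3 C–H site of 1, so a radical bromination has only one place to go.

## Alternatives that were turned down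

**Alternative 1: C3–C4 bond by nickel-catalysed reductive cyclisation.**
- Disconnection: the C3–C4 bond of ring B, back to the aldehyde–alkyne A1, methyl 3-(2-oxoethyl)-4-(prop-2-yn-1-yloxy)benzoate.
- Forward key step: a zerovalent nickel catalyst (Ni(cod)2 with the carbene ligand 1,3-dimesitylimidazol-2-ylidene) and Et3SiH would join the terminal alkyne and the aldehyde through an oxanickelacycle. Silane σ-bond metathesis and C–H reductive elimination would then give A2, methyl 3-methylene-4-[(triethylsilyl)oxy]-2,3,4,5-tetrahydro-1-benzoxepine-7-carboxylate (racemic).
- For it: the ring closure belongs to an established reaction class and is catalytic. It installs the exocyclic methylene in the ring-forming step, so no ketone methylenation is needed. On precedent for the ring closure it is stronger than the chosen route.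
- Against it: the C4 oxygen of A2 is not wanted in the target. It must be removed as the C4=C5 alkene through an allylic leaving group, where ionisation, attack at the exocyclic CH2 with allylic shift, and migration of the exocyclic alkene all compete. A stereocentre is made only to be destroyed. The arylacetaldehyde A1 is enolisable and self-condensing, and needs several steps to make (allylation, Claisen rearrangement, propargylation, oxidative cleavage). The benzoate must later be reduced beside the diene.
- Comparison: about ten steps against seven. The chosen route starts with C4=C5 at the right oxidation level and geometry and needs no elimination; in exchange it accepts an untested ring-forming step.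

**Alternative 2: O1–C9a bond by nitrile-activated SNAr.**
- Disconnection: the aryl–oxygen bond, back to the cis dienol A3, 4-fluoro-3-[(1Z)-3-(hydroxymethyl)buta-1,3-dien-1-yl]benzonitrile.
- Forward key step: with Cs2CO3 in DMSO the primary alkoxide would attack the fluorine-bearing carbon para to the nitrile, pass through a Meisenheimer adduct and lose fluoride. This would give A4, 3-methylene-2,3-dihydro-1-benzoxepine-7-carbonitrile, with the whole diene already present.
- For it: the key step is ordinary SNAr chemistry with no untested element, and the exocyclic alkene never has to be made from a ketone on the sensitive ring. On these two points it is stronger than the chosen route.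
- Against it: the difficulty moves into A3. Its cis alkene must be made selectively, for example by partial reduction of a conjugated enyne or by a cis-selective olefination, next to a reducible 1,1-disubstituted alkene and a free allylic alcohol. Only one group activates the fluoride. After ring closure the nitrile needs two reductions (to the aldehyde, then to the alcohol) in the presence of the diene.
- Comparison: the step count is similar. The chosen route obtains the cis alkene from the lactone ring without any selective step, uses a commodity starting material, and needs no redox adjustment on ring A.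

**Alternative 3: photochemical ring expansion of a chromene.**
- Disconnection: the O1–C2 bond of a 2,5-dihydro-1-benzoxepine, back to the chromene A5, methyl 2,2-dimethyl-2H-chromene-6-carboxylate.
- Forward key step: irradiation near 300–350 nm in flow would break the pyran O–C bond of A5. A 1,7-hydrogen shift from one geminal methyl group to oxygen would give the cis dienylphenol A6, methyl 4-hydroxy-3-[(1Z)-3-methylbuta-1,3-dien-1-yl]benzoate. A second photon would add the phenolic O–H across the diene termini to give A7, methyl 3-methyl-2,5-dihydro-1-benzoxepine-7-carboxylate.
- For it: it is the shortest construction of the benzoxepine core, uses no reagents and is fully atom-economic. On step economy for the ring system alone it beats the chosen route.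
- Against it: A7 has the wrong unsaturation pattern. C3 carries a methyl group, the alkene is at C3=C4 and C5 is saturated. Reaching the target needs a net dehydrogenation: functionalisation of C5 and then a 1,4-elimination that must take a methyl hydrogen and not a C2 hydrogen, which would give the fully unsaturated oxepine. The two-photon sequence competes with re-closure to A5 and with secondary photochemistry of A6 and A7. The ester must still be reduced.
- Comparison: the chosen key step delivers C3 as a ketone with C4=C5 in place, which is the pattern the target needs, so nothing has to be repaired after ring formation.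

Key step: step 4

Remark on the chemistry: 14 has no stereocentre, so the route needs no stereocontrol beyond keeping the cis C4=C5 alkene of the lactone; the carbenoid is made by bromine–lithium exchange so that no methylating by-product is present when the phenoxide is set free.

## Route

Step 1
Reactants: 1 6-methyl-2H-chromen-2-one
Product: 2 6-(bromomethyl)-2H-chromen-2-one
Conditions: NBS (1.05 equiv), AIBN (cat.), PhCF3, 85 °C
Reagents that add atoms: N-bromosuccinimide, O=C1CCC(=O)N1Br
Why: Wohl–Ziegler benzylic bromination; the radical chain abstracts hydrogen from the only sp3 C–H group of 1, and the low standing concentration of Br2 keeps ionic addition to the electron-poor C3=C4 bond slow, while the small excess of NBS limits a second bromination.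

Step 2
Reactants: 2 6-(bromomethyl)-2H-chromen-2-one
Product: 3 6-(hydroxymethyl)-2H-chromen-2-one
Conditions: CaCO3, dioxane/H2O (1:1), reflux
Reagents that add atoms: water, O
Why: Solvolysis of a primary benzylic bromide in hot aqueous dioxane; CaCO3 only takes up the HBr released, so the medium never becomes basic enough to open the lactone, and any opened cis-hydroxycinnamate would relactonise on acidic work-up.

Step 3
Reactants: 3 6-(hydroxymethyl)-2H-chromen-2-one
Product: 4 6-{[(triisopropylsilyl)oxy]methyl}-2H-chromen-2-one
Conditions: TIPSCl, imidazole, DMF, rt
Reagents that add atoms: triisopropylsilyl chloride, CC(C)[Si](Cl)(C(C)C)C(C)C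
Why: Imidazole-promoted silylation of a primary alcohol; the triisopropylsilyl ether is chosen because it withstands the alkyllithium of step 4 and the Lewis-acidic titanium reagent of step 5 and is later removed by fluoride without acid.

Step 4
Reactants: 4 6-{[(triisopropylsilyl)oxy]methyl}-2H-chromen-2-one, 5 bromochloromethane
Product: 9 7-{[(triisopropylsilyl)oxy]methyl}-1-benzoxepin-3(2H)-one, via chloromethyllithium 6 (not isolated), via tetrahedral lithium alkoxide 7 (not isolated), via (Z)-chloromethyl enone phenoxide 8 (not isolated)
Conditions: BrCH2Cl (5, 1.3 equiv), n-BuLi (1.15 equiv, added slowly), THF (0.05 M), −78 °C, 45 min; then DMF, −78 °C → rt; aq. NH4Cl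
Reagents that add atoms: bromochloromethane (5), ClCBr, which delivers its CH2 group as chloromethyllithium (6), [Li]CCl
Why: Proposed new method: bromine–lithium exchange between n-BuLi and 5 should outrun addition of n-BuLi to the lactone, so 6 forms in the presence of 4 and is trapped at once by 1,2-addition to the lactone carbonyl, which makes the C2–C3 bond and gives the tetrahedral alkoxide 7. On warming, 7 should collapse by expelling the aryloxide, a far better leaving group than an alkoxide, and the cis geometry inherited from the lactone keeps the phenoxide oxygen of 8 within reach of the CH2Cl carbon. An intramolecular SN2 displacement at this α-keto carbon (7-exo-tet: the O–C bond forms inside the new ring and chloride leaves outside it) then makes the O1–C2 bond and closes ring B, with DMF added to loosen the lithium phenoxide ion pair. The closest known reactions are the homologation of esters and lactones to α-chloro ketones with halomethyllithium carbenoids and the O-alkylation of phenoxides by α-halo ketones; joining them into a one-flask one-carbon ring expansion of a coumarin lactone is the untested part. No stereocentre is formed, and the C4=C5 alkene stays cis because it is never broken. The selectivity needed is carbonyl addition over conjugate addition and one addition only: the hard, charge-localised lithium carbenoid at −78 °C favours 1,2-attack, the hold at −78 °C lets the small surplus of the thermally fragile carbenoid decay before 7 opens, and the ring-opened form 8 is a phenoxide-conjugated enone and therefore a poor electrophile. Making 6 from 5 with n-BuLi leaves only 1-bromobutane in the flask, which is far less reactive toward the phenoxide than the internal α-chloro ketone, whereas exchange on chloroiodomethane with MeLi would leave iodomethane, a competent O-methylating agent during the DMF warm-up.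

Step 5
Reactants: 9 7-{[(triisopropylsilyl)oxy]methyl}-1-benzoxepin-3(2H)-one, 10 dibromomethane
Product: 11 triisopropyl[(3-methylene-2,3-dihydro-1-benzoxepin-7-yl)methoxy]silane
Conditions: Zn, CH2Br2 (10), TiCl4, THF, −40 → 5 °C (reagent pre-formed); then 9, CH2Cl2, 0 °C → rt; aq. NaHCO3
Reagents that add atoms: dibromomethane (10), BrCBr
Why: Takai–Lombardo methylenation; the gem-dimetallic reagent from Zn, CH2Br2 and TiCl4 transfers CH2 to the ketone carbonyl in a Wittig-like olefination but is essentially non-basic, so the acidic C2 hydrogens are left alone and the enone is attacked at the carbonyl carbon; the silyl ether and the aryl ether should tolerate the reagent at 0 °C.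

Step 6
Reactants: 11 triisopropyl[(3-methylene-2,3-dihydro-1-benzoxepin-7-yl)methoxy]silane
Product: 12 (3-methylene-2,3-dihydro-1-benzoxepin-7-yl)methanol
Conditions: Bu4NF, THF, 0 °C → rt
Reagents that add atoms: none
Why: Fluoride-induced desilylation driven by the strong Si–F bond; the conditions are non-acidic, so the exocyclic alkene should not migrate into the ring.

Step 7
Reactants: 12 (3-methylene-2,3-dihydro-1-benzoxepin-7-yl)methanol, 13 stearoyl chloride
Product: 14 (3-methylene-2,3-dihydro-1-benzoxepin-7-yl)methyl octadecanoate
Conditions: stearoyl chloride (13), Et3N, DMAP (cat.), CH2Cl2, 0 °C → rt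
Reagents that add atoms: stearoyl chloride (13), CCCCCCCCCCCCCCCCCC(=O)Cl
Why: Acylation of a primary benzylic alcohol by an acid chloride under nucleophilic catalysis by DMAP (through the acylpyridinium ion); Et3N takes up the HCl so that the acid-sensitive diene never meets acid.

## Compound list

1 | 6-methyl-2H-chromen-2-one (6-methylcoumarin) | Cc1ccc2oc(=O)ccc2c1 | starting material
2 | 6-(bromomethyl)-2H-chromen-2-one | BrCc1ccc2oc(=O)ccc2c1 | intermediate
3 | 6-(hydroxymethyl)-2H-chromen-2-one | OCc1ccc2oc(=O)ccc2c1 | intermediate
4 | 6-{[(triisopropylsilyl)oxy]methyl}-2H-chromen-2-one | O=c1ccc2cc(CO[Si](C(C)C)(C(C)C)C(C)C)ccc2o1 | intermediate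
5 | bromochloromethane | ClCBr | starting material
6 | chloromethyllithium (formed in the flask, not isolated) | [Li]CCl | intermediate
7 | lithium 2-(chloromethyl)-6-{[(triisopropylsilyl)oxy]methyl}-2H-chromen-2-olate (racemic, one enantiomer drawn; not isolated) | [Li+].[O-][C@@]1(CCl)C=Cc2cc(CO[Si](C(C)C)(C(C)C)C(C)C)ccc2O1 | intermediate
8 | lithium 2-[(1Z)-4-chloro-3-oxobut-1-en-1-yl]-4-{[(triisopropylsilyl)oxy]methyl}phenolate (not isolated) | [Li+].[O-]c1ccc(CO[Si](C(C)C)(C(C)C)C(C)C)cc1/C=C\C(=O)CCl | intermediate
9 | 7-{[(triisopropylsilyl)oxy]methyl}-1-benzoxepin-3(2H)-one | O=C1COc2ccc(CO[Si](C(C)C)(C(C)C)C(C)C)cc2C=C1 | intermediate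
10 | dibromomethane | BrCBr | starting material
11 | triisopropyl[(3-methylene-2,3-dihydro-1-benzoxepin-7-yl)methoxy]silane | C=C1C=Cc2cc(CO[Si](C(C)C)(C(C)C)C(C)C)ccc2OC1 | intermediate
12 | (3-methylene-2,3-dihydro-1-benzoxepin-7-yl)methanol | C=C1C=Cc2cc(CO)ccc2OC1 | intermediate
13 | stearoyl chloride (octadecanoyl chloride) | CCCCCCCCCCCCCCCCCC(=O)Cl | starting material
14 | (3-methylene-2,3-dihydro-1-benzoxepin-7-yl)methyl octadecanoate | C=C1C=Cc2cc(COC(=O)CCCCCCCCCCCCCCCCC)ccc2OC1 | target

## Step count and least certain steps

Total steps: 7. Longest linear sequence: 7 steps (1 to 14); 5, 10 and 13 enter in steps 4, 5 and 7.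

**Step 4 (key step, proposed new method).**
- What may go wrong: a second carbenoid addition if the tetrahedral alkoxide opens while carbenoid is still present, or butyl transfer to the lactone if the halogen–lithium exchange is not fast enough. The ring-opened phenoxide may lose its cis geometry by rotation about C4–C5, because its push–pull delocalisation lowers the barrier; the oxygen then cannot reach C2. Epoxide closure of the tetrahedral alkoxide before it opens, and intermolecular O-alkylation, are further risks. Running addition and closure in separate flasks would only vary the conditions.
- Fallback (known chemistry, ring B closed at C4=C5): it sets out from 4 and comes back at 9. Ozonolysis of the C3=C4 bond of 4 (O3, CH2Cl2/MeOH, −78 °C; Me2S; aq. NaHCO3 to hydrolyse the aryl glyoxylate) would give 2-hydroxy-5-{[(triisopropylsilyl)oxy]methyl}benzaldehyde F1. Opening of 2-vinyloxirane at its terminal carbon by the phenoxide (K2CO3, DMF, 70 °C) would give 2-[(2-hydroxybut-3-en-1-yl)oxy]-5-{[(triisopropylsilyl)oxy]methyl}benzaldehyde F2. Wittig methylenation (Ph3P=CH2, THF, 0 °C) would give 1-(2-ethenyl-4-{[(triisopropylsilyl)oxy]methyl}phenoxy)but-3-en-2-ol F3. Ring-closing metathesis with the second-generation Grubbs catalyst (CH2Cl2, 40 °C) would form the C4=C5 bond, necessarily cis in a seven-membered ring, and give 7-{[(triisopropylsilyl)oxy]methyl}-2,3-dihydro-1-benzoxepin-3-ol F4. Oxidation of the allylic alcohol with MnO2 (CH2Cl2, rt) returns to 9.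

**Step 5.**
- What may go wrong: reductive coupling of the aryl-conjugated enone by low-valent titanium, Lewis-acid-promoted migration of the new exocyclic alkene into the ring, or partial loss of the silyl ether.
- Fallback (Peterson olefination): it sets out from 9 and comes back at 11. Addition of the organocerium reagent from Me3SiCH2MgCl and CeCl3 (THF, −78 °C), which is weakly basic and adds at the carbonyl carbon, would give 7-{[(triisopropylsilyl)oxy]methyl}-3-[(trimethylsilyl)methyl]-2,3-dihydro-1-benzoxepin-3-ol F5. Syn-elimination with KH (THF, 0 °C → rt) would give 11.

**Step 1.**
- What may go wrong: loss of mono-selectivity through a second benzylic bromination, and ionic bromination across C3=C4 if HBr and Br2 build up.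
- Fallback (through the aldehyde oxidation level): it sets out from 1 and comes back at 3, bypassing 2 and step 2. Bromination is driven to completion with NBS (2.2 equiv, AIBN, PhCF3, reflux) to give 6-(dibromomethyl)-2H-chromen-2-one F6. Hydrolysis with AgNO3 in aqueous ethanol would give 2-oxo-2H-chromene-6-carbaldehyde F7. Brief reduction with NaBH4 (MeOH/THF, 0 °C), which takes the aldehyde well before the lactone, gives 3.

**Step 2.**
- What may go wrong: slow solvolysis, etherification of the product alcohol by unreacted bromide, and partial opening of the lactone on long heating.
- Fallback (acetate route): it sets out from 2 and comes back at 3. Displacement with KOAc (DMF, 60 °C) would give (2-oxo-2H-chromen-6-yl)methyl acetate F8. Acid-catalysed methanolysis (HCl cat., MeOH, rt), to which the lactone is inert, gives 3.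

## Further compounds

F1 | step 4 | 2-hydroxy-5-{[(triisopropylsilyl)oxy]methyl}benzaldehyde | O=Cc1cc(CO[Si](C(C)C)(C(C)C)C(C)C)ccc1O
F2 | step 4 | 2-[(2-hydroxybut-3-en-1-yl)oxy]-5-{[(triisopropylsilyl)oxy]methyl}benzaldehyde (racemic, one enantiomer drawn) | O=Cc1cc(CO[Si](C(C)C)(C(C)C)C(C)C)ccc1OC[C@@H](O)C=C
F3 | step 4 | 1-(2-ethenyl-4-{[(triisopropylsilyl)oxy]methyl}phenoxy)but-3-en-2-ol (racemic, one enantiomer drawn) | C=Cc1cc(CO[Si](C(C)C)(C(C)C)C(C)C)ccc1OC[C@@H](O)C=C
F4 | step 4 | 7-{[(triisopropylsilyl)oxy]methyl}-2,3-dihydro-1-benzoxepin-3-ol (racemic, one enantiomer drawn) | O[C@@H]1COc2ccc(CO[Si](C(C)C)(C(C)C)C(C)C)cc2C=C1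
F5 | step 5 | 7-{[(triisopropylsilyl)oxy]methyl}-3-[(trimethylsilyl)methyl]-2,3-dihydro-1-benzoxepin-3-ol (racemic, one enantiomer drawn) | C[Si](C)(C)C[C@@]1(O)COc2ccc(CO[Si](C(C)C)(C(C)C)C(C)C)cc2C=C1
F6 | step 1 | 6-(dibromomethyl)-2H-chromen-2-one | O=c1ccc2cc(C(Br)Br)ccc2o1
F7 | step 1 | 2-oxo-2H-chromene-6-carbaldehyde | O=Cc1ccc2oc(=O)ccc2c1
F8 | step 2 | (2-oxo-2H-chromen-6-yl)methyl acetate | CC(=O)OCc1ccc2oc(=O)ccc2c1
A1 | alternative 1 | methyl 3-(2-oxoethyl)-4-(prop-2-yn-1-yloxy)benzoate | COC(=O)c1ccc(OCC#C)c(CC=O)c1
A2 | alternative 1 | methyl 3-methylene-4-[(triethylsilyl)oxy]-2,3,4,5-tetrahydro-1-benzoxepine-7-carboxylate (racemic, one enantiomer drawn) | COC(=O)c1ccc2OCC(=C)[C@@H](O[Si](CC)(CC)CC)Cc2c1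
A3 | alternative 2 | 4-fluoro-3-[(1Z)-3-(hydroxymethyl)buta-1,3-dien-1-yl]benzonitrile | N#Cc1ccc(F)c(/C=C\C(=C)CO)c1
A4 | alternative 2 | 3-methylene-2,3-dihydro-1-benzoxepine-7-carbonitrile | N#Cc1ccc2OCC(=C)C=Cc2c1
A5 | alternative 3 | methyl 2,2-dimethyl-2H-chromene-6-carboxylate | COC(=O)c1ccc2OC(C)(C)C=Cc2c1
A6 | alternative 3 | methyl 4-hydroxy-3-[(1Z)-3-methylbuta-1,3-dien-1-yl]benzoate | COC(=O)c1ccc(O)c(/C=C\C(C)=C)c1
A7 | alternative 3 | methyl 3-methyl-2,5-dihydro-1-benzoxepine-7-carboxylate | COC(=O)c1ccc2OCC(C)=CCc2c1
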